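A direct plan would contract (R)-pulegone to a cyclopentane β-keto ester, vinylate it and add methyl iodoacetate across the vinyl group to give iodide A1. A radical 1,2-acyl shift ending in allyl transfer would then expand the ring to cyclohexanone A2, an isopropenyl metal would add with lactonisation to give bridged lactone A3, and cross-metathesis to alkylidene lactone A4 followed by double-bond migration would finish the butenolide. Its weakest steps would be:
- the ring expansion with allyl transfer, an untested cascade that would have to outrun direct allylation and set the quaternary C1 between two stereocentres;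
- the cross-metathesis, which would join a neopentylic allyl group to an α-methylene lactone beside an isopropenyl group and should be slow and prone to homodimers;
- the final migration of the exocyclic alkene into the lactone ring, which would add length without complexity and put the other alkenes at risk.

The new route rests on the C1–C8 and C5–O6 bonds of the 6-oxabicyclo[3.2.1]octan-7-one. An open-chain (Z)-diene that carries an α-bromo-γ-butyrolactone at the future C1 would be isomerised in one operation. The C1 radical closes the cyclohexane by 6-endo attack on C8; the allyl cation at C5 is captured by the lactone carbonyl (C7), which lies 1,3-diaxial to C5 in the chair; bromide opens the old lactone to a 2-bromoethyl arm. Ring, bridged lactone and the C1, C5 and C8 stereocentres thus arise together from the single C2 stereocentre. No ring expansion, metathesis or alkene migration is needed.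

Key step: step 8

Remark: C1–C8 are the atoms of the bicyclic core of the target (C1 quaternary, C2 CHCH3, C5 C–O, O6, C7 C=O, C8 CH) and are used for the open-chain precursors too; the lactone α-carbon (future C1) is carried as a mixture of epimers up to 14 because step 8 makes it a planar radical.

Step 1
Reactants: 1 methyl hydrogen (R)-3-methylglutarate [(3R)-5-methoxy-3-methyl-5-oxopentanoic acid]
Product: 3 (4R)-4-methyloxan-2-one, via hydroxy ester 2 (not isolated)
Conditions: BH3·SMe2, THF, 0 → 25 °C; then TsOH·H2O (cat.), PhMe, 80 °C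
Reagents that add atoms: none
Why: Borane reduces the free carboxylic acid chemoselectively beside the methyl ester (acid-selective borane reduction) and acid-catalysed lactonisation then expels methanol, while the (R) stereocentre, the future C2, is untouched.

Step 2
Reactants: 3 (4R)-4-methyloxan-2-one; 4 ethylene oxide
Product: 6 3-[(2R)-4-hydroxybutan-2-yl]oxolan-2-one (both epimers at C3 of the lactone), via hydroxyethyl δ-lactone 5 (not isolated)
Conditions: LiN(i-Pr)2, THF, −78 °C; Et2AlCl; ethylene oxide, −78 → 0 °C; then 1 M HCl, 25 °C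
Reagents that add atoms: ethylene oxide (4), C1CO1
Why: Enolate alkylation with an epoxide (the aluminium enolate of 3 opens ethylene oxide) followed by acid-mediated translactonisation to the more stable γ-lactone, which frees the primary alcohol at the future C4; the new α-stereocentre needs no control because it is planarised in step 8.

Step 3
Reactants: 6 3-[(2R)-4-hydroxybutan-2-yl]oxolan-2-one
Product: 7 3-[(2R)-4-iodobutan-2-yl]oxolan-2-one
Conditions: I2, PPh3, imidazole, CH2Cl2, 0 → 25 °C
Reagents that add atoms: iodine, II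
Why: Appel-type iodination converts the primary alcohol into the iodide by SN2 displacement of the oxyphosphonium group without touching the lactone.

Step 4
Reactants: 8 methyl 4-oxobutanoate
Product: 9 methyl 5,5-dichloropent-4-enoate
Conditions: PPh3, CCl4, THF, 60 °C
Reagents that add atoms: carbon tetrachloride, ClC(Cl)(Cl)Cl
Why: Wittig-type dichloromethylenation of the aldehyde with Ph3P=CCl2 generated from PPh3 and CCl4 (the chlorine analogue of the Ramirez dibromo-olefination).

Step 5
Reactants: 7 3-[(2R)-4-iodobutan-2-yl]oxolan-2-one; 9 methyl 5,5-dichloropent-4-enoate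
Product: 11 methyl (4Z,8R)-5-chloro-8-(2-oxooxolan-3-yl)non-4-enoate, via alkylzinc iodide 10 (not isolated)
Conditions: Zn dust (I2-activated), DMA, 40 °C; then 9, PdCl2(DPEphos) (5 mol%), THF, 25 → 50 °C
Reagents that add atoms: methyl 5,5-dichloropent-4-enoate (9), COC(=O)CCC=C(Cl)Cl
Why: Zinc inserts into the primary C–I bond and the Negishi monoalkylation of a 1,1-dichloro-1-alkene is trans-selective (oxidative addition at the less hindered C–Cl bond trans to the chain), so the tether should end trans and the remaining chlorine cis to the propanoate arm.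

Step 6
Reactants: 11 methyl (4Z,8R)-5-chloro-8-(2-oxooxolan-3-yl)non-4-enoate; 12 isopropenylmagnesium bromide
Product: 13 methyl (4Z,8R)-8-(2-oxooxolan-3-yl)-5-(prop-1-en-2-yl)non-4-enoate
Conditions: CH2=C(CH3)MgBr, ZnBr2, THF, 0 °C; then 11, Pd(t-Bu3P)2 (5 mol%), THF/NMP, 50 °C
Reagents that add atoms: isopropenylmagnesium bromide (12), C=C(C)[Mg]Br
Why: Second Negishi coupling of the alkenyl chloride with isopropenylzinc bromide proceeds with retention of the alkene configuration, which places the isopropenyl group cis and the tether trans to the propanoate arm.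

Step 7
Reactants: 13 methyl (4Z,8R)-8-(2-oxooxolan-3-yl)-5-(prop-1-en-2-yl)non-4-enoate
Product: 14 methyl (4Z,8R)-8-(3-bromo-2-oxooxolan-3-yl)-5-(prop-1-en-2-yl)non-4-enoate (both epimers at the C–Br carbon)
Conditions: LiN(SiMe3)2 (1.05 equiv), THF, −78 → −40 °C; then BrCl2C–CCl2Br, −78 °C
Reagents that add atoms: 1,2-dibromo-1,1,2,2-tetrachloroethane, BrC(Cl)(Cl)C(Cl)(Cl)Br
Why: Enolate halogenation, in which the γ-lactone α-hydrogen is several pK units more acidic than that of the open-chain methyl ester, so one equivalent of the silylamide should enolise the lactone selectively; the configuration of the new C–Br centre is irrelevant.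

Step 8
Reactants: 14 methyl (4Z,8R)-8-(3-bromo-2-oxooxolan-3-yl)-5-(prop-1-en-2-yl)non-4-enoate
Product: 18 methyl 3-[(1R,2R,5S,8R)-1-(2-bromoethyl)-2-methyl-7-oxo-5-(prop-1-en-2-yl)-6-oxabicyclo[3.2.1]octan-8-yl]propanoate, via α-acyl radical 15 (not isolated), via allyl cation 16 (not isolated), via dialkoxycarbenium ion 17 (not isolated)
Conditions: CuBr (10 mol%), tris(2-pyridylmethyl)amine (10 mol%), ClCH2CH2Cl (0.01 M), 80 °C, degassed
Reagents that add atoms: none
Why: Proposed new method: monovalent copper abstracts bromine from 14 to give the planar tertiary α-acyl radical 15 (both epimers of 14 converge), which adds 6-endo-trig to C8 of the diene; the allyl radical is oxidised by divalent copper, directly or through its allylic bromide, to cation 16, the axial lactone carbonyl attacks C5 to give the bridged dialkoxycarbenium ion 17, and bromide opens the old O–CH2 bond by SN2 to release 18, so that the whole step is an isomerisation. The closest known reaction types are the copper-catalysed atom-transfer radical cyclisation of α-halo esters, the radical addition of α-halo esters to alkenes with lactonisation of the γ-halo ester (or its oxidative Mn(OAc)3 version with unsaturated malonic acids) and the opening of 1,3-dioxolan-2-ylium ions by halide; new is their union on a 1,3-diene with transposition of a lactone. The cyclohexane is closed by the 6-endo radical addition (C1–C8; attack at the fully substituted C5 would be hindered and give an unstabilised radical), and the γ-lactone bridge (O6–C5) by five-membered capture of the cation by the carbonyl oxygen that lies 1,3-diaxial to C5, capture at the CH2 terminus needing a seven-membered ring. C8 is set by the (Z)-alkene, whose arm trans to the tether becomes equatorial in the chair transition state that keeps the C2 methyl equatorial; C1 is set in the same chair, in which the lactone CH2 should take the equatorial site beside C2–H and the smaller, planar carbonyl the axial site (no CH2/CH2 eclipsing across C1–C2, lower A value), and C5 follows from the bridge. The step needs attack at C8 to beat 7-endo attack at the isopropenyl CH2: the arm cis to the isopropenyl group twists the diene, and only bonding at C8 relieves this strain while the new radical centre comes into conjugation. High dilution suppresses intermolecular addition, and bromide capture of 16 is reversible, so that lactone 18 is the sink.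

Step 9
Reactants: 19 3-bromooxolan-2-one (α-bromo-γ-butyrolactone); 20 thiophenol
Product: 21 3-(phenylsulfanyl)oxolan-2-one (racemic)
Conditions: Et3N, CH2Cl2, 0 → 25 °C
Reagents that add atoms: thiophenol (20), Sc1ccccc1
Why: SN2 displacement of the activated α-bromide by thiophenolate (thioether formation).

Step 10
Reactants: 18 methyl 3-[(1R,2R,5S,8R)-1-(2-bromoethyl)-2-methyl-7-oxo-5-(prop-1-en-2-yl)-6-oxabicyclo[3.2.1]octan-8-yl]propanoate; 21 3-(phenylsulfanyl)oxolan-2-one
Product: 22 methyl 3-[(1R,2R,5S,8R)-2-methyl-7-oxo-1-{2-[2-oxo-3-(phenylsulfanyl)oxolan-3-yl]ethyl}-5-(prop-1-en-2-yl)-6-oxabicyclo[3.2.1]octan-8-yl]propanoate (both epimers at the sulfur-bearing carbon)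
Conditions: 21, LiN(SiMe3)2, THF, −78 °C; then 18, DMPU, Bu4NI (cat.), −78 → 25 °C
Reagents that add atoms: 3-(phenylsulfanyl)oxolan-2-one (21), O=C1OCCC1Sc1ccccc1
Why: SN2 alkylation of the sulfur-stabilised lactone enolate by the primary bromide, the classical entry to α-alkyl butenolides; the bridged lactone has no α-hydrogen, the methyl ester is too weakly acidic for this soft enolate, and the new sulfide centre is destroyed in step 11.

Step 11
Reactants: 22 methyl 3-[(1R,2R,5S,8R)-2-methyl-7-oxo-1-{2-[2-oxo-3-(phenylsulfanyl)oxolan-3-yl]ethyl}-5-(prop-1-en-2-yl)-6-oxabicyclo[3.2.1]octan-8-yl]propanoate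
Product: 24 methyl 3-[(1R,2R,5S,8R)-2-methyl-7-oxo-1-[2-(2-oxo-2,5-dihydrofuran-3-yl)ethyl]-5-(prop-1-en-2-yl)-6-oxabicyclo[3.2.1]octan-8-yl]propanoate (CNP0209666.1), via sulfoxide 23 (not isolated)
Conditions: mCPBA (1.0 equiv), CH2Cl2, −78 °C; then PhMe, CaCO3, 110 °C
Reagents that add atoms: none
Why: Chemoselective sulfide oxidation (far faster than epoxidation of the isopropenyl group at −78 °C) and thermal syn-elimination of benzenesulfenic acid (sulfoxide pyrolysis) toward the ring CH2 give the conjugated endocyclic butenolide without touching any stereocentre.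

Compound list

1 | methyl hydrogen (R)-3-methylglutarate, (3R)-5-methoxy-3-methyl-5-oxopentanoic acid | OC(=O)C[C@@H](C)CC(=O)OC | starting material
2 | methyl (3R)-5-hydroxy-3-methylpentanoate | OCC[C@@H](C)CC(=O)OC | intermediate
3 | (4R)-4-methyloxan-2-one | C[C@@H]1CCOC(=O)C1 | intermediate
4 | ethylene oxide (oxirane) | C1CO1 | starting material
5 | (4R)-3-(2-hydroxyethyl)-4-methyloxan-2-one (C3 epimers) | C[C@@H]1CCOC(=O)C1CCO | intermediate
6 | 3-[(2R)-4-hydroxybutan-2-yl]oxolan-2-one (epimers at lactone C3) | OCC[C@@H](C)C1CCOC1=O | intermediate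
7 | 3-[(2R)-4-iodobutan-2-yl]oxolan-2-one (epimers at lactone C3) | ICC[C@@H](C)C1CCOC1=O | intermediate
8 | methyl 4-oxobutanoate | COC(=O)CCC=O | starting material
9 | methyl 5,5-dichloropent-4-enoate | COC(=O)CCC=C(Cl)Cl | intermediate
10 | [(3R)-3-(2-oxooxolan-3-yl)butyl]zinc iodide | I[Zn]CC[C@@H](C)C1CCOC1=O | intermediate
11 | methyl (4Z,8R)-5-chloro-8-(2-oxooxolan-3-yl)non-4-enoate | COC(=O)CC/C=C(\Cl)CC[C@@H](C)C1CCOC1=O | intermediate
12 | isopropenylmagnesium bromide | C=C(C)[Mg]Br | starting material
13 | methyl (4Z,8R)-8-(2-oxooxolan-3-yl)-5-(prop-1-en-2-yl)non-4-enoate | COC(=O)CC/C=C(\C(C)=C)CC[C@@H](C)C1CCOC1=O | intermediate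
14 | methyl (4Z,8R)-8-(3-bromo-2-oxooxolan-3-yl)-5-(prop-1-en-2-yl)non-4-enoate (C–Br epimers) | COC(=O)CC/C=C(\C(C)=C)CC[C@@H](C)C1(Br)CCOC1=O | intermediate
15 | tertiary α-acyl radical at the lactone α-carbon of 14 (bromine removed) | COC(=O)CC/C=C(\C(C)=C)CC[C@@H](C)[C]1CCOC1=O | intermediate
16 | spirocyclic allyl cation: 2-oxaspiro[4.5]decan-1-one with the 10-methyl, the 6-(3-methoxy-3-oxopropyl) arm and the lactone carbonyl cis, positive charge shared by ring C7 and the isopropenyl CH2 | C=C(C)[C+]1CC[C@@H](C)[C@]2(CCOC2=O)[C@H]1CCC(=O)OC | intermediate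
17 | bridged dialkoxycarbenium bromide: C7 bonded to O6 (on C5) and to the oxygen of the former γ-lactone | C=C(C)[C@@]12CC[C@@H](C)[C@]3(CCO[C+]3O1)[C@H]2CCC(=O)OC.[Br-] | intermediate
18 | methyl 3-[(1R,2R,5S,8R)-1-(2-bromoethyl)-2-methyl-7-oxo-5-(prop-1-en-2-yl)-6-oxabicyclo[3.2.1]octan-8-yl]propanoate | C=C(C)[C@@]12CC[C@@H](C)[C@@](CCBr)(C(=O)O1)[C@H]2CCC(=O)OC | intermediate
19 | 3-bromooxolan-2-one (racemic) | BrC1CCOC1=O | starting material
20 | thiophenol | Sc1ccccc1 | starting material
21 | 3-(phenylsulfanyl)oxolan-2-one (racemic) | O=C1OCCC1Sc1ccccc1 | intermediate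
22 | methyl 3-[(1R,2R,5S,8R)-2-methyl-7-oxo-1-{2-[2-oxo-3-(phenylsulfanyl)oxolan-3-yl]ethyl}-5-(prop-1-en-2-yl)-6-oxabicyclo[3.2.1]octan-8-yl]propanoate (epimers at C–S) | C=C(C)[C@@]12CC[C@@H](C)[C@@](CCC3(Sc4ccccc4)CCOC3=O)(C(=O)O1)[C@H]2CCC(=O)OC | intermediate
23 | methyl 3-[(1R,2R,5S,8R)-2-methyl-7-oxo-1-{2-[2-oxo-3-(phenylsulfinyl)oxolan-3-yl]ethyl}-5-(prop-1-en-2-yl)-6-oxabicyclo[3.2.1]octan-8-yl]propanoate (sulfoxide diastereomers) | C=C(C)[C@@]12CC[C@@H](C)[C@@](CCC3(S(=O)c4ccccc4)CCOC3=O)(C(=O)O1)[C@H]2CCC(=O)OC | intermediate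
24 | methyl 3-[(1R,2R,5S,8R)-2-methyl-7-oxo-1-[2-(2-oxo-2,5-dihydrofuran-3-yl)ethyl]-5-(prop-1-en-2-yl)-6-oxabicyclo[3.2.1]octan-8-yl]propanoate (CNP0209666.1) | C=C(C)[C@@]12CC[C@@H](C)[C@@](CCC3=CCOC3=O)(C(=O)O1)[C@H]2CCC(=O)OC | target

Total step count: 11. Longest linear sequence: 9 steps (1, 2, 3, 5, 6, 7, 8, 10, 11); steps 4 and 9 are side branches.

Steps most likely to fail

1. Step 8 (proposed new method). The crossover from the cyclised allyl radical to the cation may be inefficient, so that the radical is reduced or the cation loses a proton instead of being captured by the lactone carbonyl. The fallback uses known reactions and runs from 14 back to 22. Reductive 6-endo radical cyclisation with Bu3SnH/AIBN (PhH, 80 °C, slow addition), in which the allyl radical takes hydrogen at its CH2 terminus, should give the isopropylidene spirolactone methyl 3-[10-methyl-1-oxo-7-(propan-2-ylidene)-2-oxaspiro[4.5]decan-6-yl]propanoate (carbonyl, methyl and arm cis) F1. Phenylselenolactonisation with PhSeCl (CH2Cl2, −78 °C), in which the lactone carbonyl opens the seleniranium ion at the ring carbon and chloride cleaves the old O–CH2 bond, should give methyl 3-[(1R,2R,5S,8R)-1-(2-chloroethyl)-2-methyl-7-oxo-5-[2-(phenylselanyl)propan-2-yl]-6-oxabicyclo[3.2.1]octan-8-yl]propanoate F2. Oxidation with H2O2 (pyridine, CH2Cl2, 0 °C) and selenoxide elimination, possible only toward a methyl group, should give methyl 3-[(1R,2R,5S,8R)-1-(2-chloroethyl)-2-methyl-7-oxo-5-(prop-1-en-2-yl)-6-oxabicyclo[3.2.1]octan-8-yl]propanoate F3, which would alkylate the enolate of 21 under the conditions of step 10 and rejoin the route at 22.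

2. Step 7. The methyl ester may be deprotonated in competition with the lactone, which would lead to bromination or condensation at the propanoate arm. The fallback runs from 13 back to 14. Saponification (LiOH, THF/H2O; then HCl to reclose the lactone) would give (4Z,8R)-8-(2-oxooxolan-3-yl)-5-(prop-1-en-2-yl)non-4-enoic acid F4. Dianion formation with LiN(i-Pr)2 (2.2 equiv, −78 °C), in which the carboxylate shields its own α-position, and bromination with BrCl2C–CCl2Br would give (4Z,8R)-8-(3-bromo-2-oxooxolan-3-yl)-5-(prop-1-en-2-yl)non-4-enoic acid F5. Esterification with TMSCHN2 (PhMe/MeOH) would then give 14.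

3. Step 2. Opening of ethylene oxide by the lactone enolate may be slow, so that the enolate condenses with unreacted lactone. The fallback runs from 3 back to 6. Allylation of the lithium enolate (LiN(i-Pr)2, THF, −78 °C; allyl bromide) would give (4R)-4-methyl-3-(prop-2-en-1-yl)oxan-2-one F6. Ozonolysis with reductive work-up (O3, CH2Cl2/MeOH, −78 °C; NaBH4) would give the hydroxyethyl lactone 5, and acid treatment as in step 2 would give 6.

Further compounds

F1 | step 8 | methyl 3-[10-methyl-1-oxo-7-(propan-2-ylidene)-2-oxaspiro[4.5]decan-6-yl]propanoate (lactone carbonyl, 10-methyl and 6-arm cis) | CC(C)=C1CC[C@@H](C)[C@]2(CCOC2=O)[C@H]1CCC(=O)OC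
F2 | step 8 | methyl 3-[(1R,2R,5S,8R)-1-(2-chloroethyl)-2-methyl-7-oxo-5-[2-(phenylselanyl)propan-2-yl]-6-oxabicyclo[3.2.1]octan-8-yl]propanoate | CC(C)([Se]c1ccccc1)[C@@]12CC[C@@H](C)[C@@](CCCl)(C(=O)O1)[C@H]2CCC(=O)OC
F3 | step 8 | methyl 3-[(1R,2R,5S,8R)-1-(2-chloroethyl)-2-methyl-7-oxo-5-(prop-1-en-2-yl)-6-oxabicyclo[3.2.1]octan-8-yl]propanoate | C=C(C)[C@@]12CC[C@@H](C)[C@@](CCCl)(C(=O)O1)[C@H]2CCC(=O)OC
F4 | step 7 | (4Z,8R)-8-(2-oxooxolan-3-yl)-5-(prop-1-en-2-yl)non-4-enoic acid | OC(=O)CC/C=C(\C(C)=C)CC[C@@H](C)C1CCOC1=O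
F5 | step 7 | (4Z,8R)-8-(3-bromo-2-oxooxolan-3-yl)-5-(prop-1-en-2-yl)non-4-enoic acid | OC(=O)CC/C=C(\C(C)=C)CC[C@@H](C)C1(Br)CCOC1=O
F6 | step 2 | (4R)-4-methyl-3-(prop-2-en-1-yl)oxan-2-one (C3 epimers) | C[C@@H]1CCOC(=O)C1CC=C
A1 | direct plan | methyl (1S,5R)-1-(1-iodo-4-methoxy-4-oxobutyl)-5-methyl-2-oxocyclopentane-1-carboxylate | C[C@@H]1CCC(=O)[C@]1(C(I)CCC(=O)OC)C(=O)OC
A2 | direct plan | methyl (1R,2R,6R)-2-(3-methoxy-3-oxopropyl)-6-methyl-3-oxo-1-(prop-2-en-1-yl)cyclohexane-1-carboxylate | O=C1CC[C@@H](C)[C@@](CC=C)(C(=O)OC)[C@H]1CCC(=O)OC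
A3 | direct plan | methyl 3-[(1R,2R,5S,8R)-2-methyl-7-oxo-5-(prop-1-en-2-yl)-1-(prop-2-en-1-yl)-6-oxabicyclo[3.2.1]octan-8-yl]propanoate | C=C(C)[C@@]12CC[C@@H](C)[C@@](CC=C)(C(=O)O1)[C@H]2CCC(=O)OC
A4 | direct plan | methyl 3-[(1R,2R,5S,8R)-2-methyl-7-oxo-1-[(2E)-2-(2-oxooxolan-3-ylidene)ethyl]-5-(prop-1-en-2-yl)-6-oxabicyclo[3.2.1]octan-8-yl]propanoate | C=C(C)[C@@]12CC[C@@H](C)[C@@](C/C=C3\CCOC3=O)(C(=O)O1)[C@H]2CCC(=O)OC
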